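**Strategy.** The methyl-bearing tetrahydrofuran ring of the 1,6-dioxaspiro[4.4]nonane (O1, C2(CH3), C3, C4, spiro C5) is treated as a carbonyl group plus a three-carbon chain. Spiro C5 and O1 are the C=O of a γ-lactone that already is the other ring (O6, C7–C9). The key step is a formal (3+2) spiroannulation in one flask: (R)-3-chlorobutylmagnesium bromide adds to the lactone (C4–C5), and the hemiketal alkoxide then displaces chloride with inversion (O1–C2), setting C2 from (S)-butane-1,3-diol. Its precursor is an open hydroxy aryl bromide carrying the (S)-γ-lactone; Pd(OAc)2-catalysed carbonylative lactonisation closes the phthalide last.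

Key step: step 5

Remark: the text labels the spiroketal atoms O1, C2 (CH–CH3), C3, C4, C5 (spiro), O6, C7 (CH–chain), C8, C9; compounds 1, 2, 4 and 8 are taken as purchasable; the spiro centre of a 1,6-dioxaspiro[4.4]nonane has little thermodynamic bias, so the 5S isomer is secured by separation.

Step 1
Reactants: 1 (R)-(5-oxotetrahydrofuran-2-yl)methyl 4-methylbenzenesulfonate, 2 pent-4-en-1-ylmagnesium bromide
Product: 3 (S)-5-(hex-5-en-1-yl)dihydrofuran-2(3H)-one
Conditions: 2 (3.0 equiv), CuI (1.5 equiv), THF, −40 °C; then 1, −40 → −15 °C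
Reagents that add atoms: none
Why: Gilman-type SN2 alkylation of the primary tosylate by the magnesium dialkylcuprate formed in the flask, which leaves the lactone carbonyl alone at low temperature; the stereocentre is not touched (R becomes S only through the CIP ranking).

Step 2
Reactants: 3 (S)-5-(hex-5-en-1-yl)dihydrofuran-2(3H)-one, 4 2-bromo-3,5-dimethoxybenzaldehyde
Product: 7 (S)-5-[(S)-7-(2-bromo-3,5-dimethoxyphenyl)-7-hydroxyheptyl]dihydrofuran-2(3H)-one, via alkyldiethylborane 5 (not isolated), via dialkylzinc 6 (not isolated)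
Conditions: 3 (3.5 equiv), Et2BH (from BH3·SMe2 and BEt3), Et2O, 0 °C → rt; Et2Zn, 0 °C, then vacuum; 4 (1.0 equiv), Ti(OiPr)4 (2.0 equiv), (1R,2R)-1,2-bis(trifluoromethanesulfonamido)cyclohexane (8 mol %), toluene, −20 °C
Reagents that add atoms: none
Why: Anti-Markovnikov hydroboration and boron–zinc exchange give a functionalised dialkylzinc that tolerates the lactone and the aryl bromide (Knochel protocol), and its Ti(OiPr)4/bis(sulfonamide)-catalysed addition to the aldehyde should take place on the Si face under control of the (1R,2R)-ligand, which sets the (S)-carbinol.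

Step 3
Reactants: 8 (S)-butane-1,3-diol
Product: 9 (S)-4-bromobutan-2-ol
Conditions: CBr4 (1.05 equiv), PPh3 (1.05 equiv), CH2Cl2, −20 → 0 °C
Reagents that add atoms: carbon tetrabromide, BrC(Br)(Br)Br
Why: Appel bromination, selective for the less hindered primary hydroxyl at low temperature; the secondary carbinol stereocentre is not touched.

Step 4
Reactants: 9 (S)-4-bromobutan-2-ol
Product: 10 (R)-1-bromo-3-chlorobutane
Conditions: PPh3, N-chlorosuccinimide, CH2Cl2, 0 °C → rt
Reagents that add atoms: N-chlorosuccinimide, O=C1CCC(=O)N1Cl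
Why: Appel-type chlorination through the alkoxyphosphonium salt, which chloride opens by SN2 with inversion, so the (S)-alcohol should give the (R)-chloride while the primary bromide stays in place.

Step 5
Reactants: 7 (S)-5-[(S)-7-(2-bromo-3,5-dimethoxyphenyl)-7-hydroxyheptyl]dihydrofuran-2(3H)-one, 10 (R)-1-bromo-3-chlorobutane
Product: 13 (S)-1-(2-bromo-3,5-dimethoxyphenyl)-7-[(2S,5S,7S)-7-methyl-1,6-dioxaspiro[4.4]nonan-2-yl]heptan-1-ol, via Grignard reagent 11 (not isolated), via hemiketal alkoxide 12 (not isolated)
Conditions: 10, Mg, THF, 0 → 20 °C, decanted from excess Mg; 7, i-PrMgCl (1.0 equiv), THF, −78 °C, then 11 (1.15 equiv), −78 °C; KOt-Bu (2.5 equiv), DMPU, −78 → 40 °C; aq. NH4Cl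
Reagents that add atoms: none
Why: Proposed new method: the primary carbon of 11 adds once to the γ-lactone carbonyl at −78 °C (C4–C5) to give the tetrahedral hemiketal alkoxide 12, whose oxygen, the former carbonyl oxygen O1, then displaces the secondary chloride at C2 after exchange to the more nucleophilic potassium salt, so that a C=O bond and a 1,3-nucleophile/electrophile merge in a formal (3+2) annulation. The closest known reactions are the tetrahydrofuran and 1-pyrroline annulations of ketones and nitriles with 3-chloropropylmagnesium bromide and the anomeric O-alkylation of lactol alkoxides. The methyl-bearing ring closes 5-exo-tet, while the chain-bearing ring is the lactone ring itself, kept as the cyclic hemiketal or re-closed 5-exo-trig from the keto alkoxide with which 12 equilibrates. C2 is controlled by the chiral-pool chloride through SN2 inversion ((R)-C–Cl to (S)-C–O), whereas the spiro carbon is fixed in the same closure from the equilibrating hemiketal epimers without a strong intrinsic bias, so material epimeric at C5 is removed by chromatography and re-equilibrated with PPTS. The step needs mono-addition (tetrahedral intermediate stable at low temperature, slight excess of 11), O- over C-alkylation (the hemiketal alkoxide is far more abundant than the ketone enolate that would close a cyclopropane) and an untouched aryl bromide (a primary alkyl Grignard reagent does not exchange with it at −78 °C), the benzylic hydroxyl being masked first as its magnesium alkoxide.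

Step 6
Reactants: 13 (S)-1-(2-bromo-3,5-dimethoxyphenyl)-7-[(2S,5S,7S)-7-methyl-1,6-dioxaspiro[4.4]nonan-2-yl]heptan-1-ol
Product: 14 (S)-5,7-dimethoxy-3-{6-[(2S,5S,7S)-7-methyl-1,6-dioxaspiro[4.4]nonan-2-yl]hexyl}isobenzofuran-1(3H)-one
Conditions: Pd(OAc)2 (5 mol %), 1,1′-bis(diphenylphosphino)ferrocene (10 mol %), CO (1 atm), Et3N, DMF, 100 °C
Reagents that add atoms: carbon monoxide, [C-]#[O+]
Why: Carbonylative lactonisation of an ortho-bromobenzylic alcohol (oxidative addition to zerovalent palladium, CO insertion, capture of the acylpalladium by the benzylic hydroxyl, 5-exo-trig) should close the phthalide without touching any stereocentre, and the basic medium leaves the spiroketal configuration intact.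

**Compound list**
1 | (R)-(5-oxotetrahydrofuran-2-yl)methyl 4-methylbenzenesulfonate | Cc1ccc(cc1)S(=O)(=O)OC[C@H]1CCC(=O)O1 | starting material
2 | pent-4-en-1-ylmagnesium bromide | C=CCCC[Mg]Br | starting material
3 | (S)-5-(hex-5-en-1-yl)dihydrofuran-2(3H)-one | C=CCCCC[C@H]1CCC(=O)O1 | intermediate
4 | 2-bromo-3,5-dimethoxybenzaldehyde | COc1cc(OC)c(Br)c(C=O)c1 | starting material
5 | diethyl{6-[(2S)-5-oxotetrahydrofuran-2-yl]hexyl}borane | CCB(CC)CCCCCC[C@H]1CCC(=O)O1 | intermediate
6 | bis{6-[(2S)-5-oxotetrahydrofuran-2-yl]hexyl}zinc | O=C1CC[C@H](CCCCCC[Zn]CCCCCC[C@H]2CCC(=O)O2)O1 | intermediate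
7 | (S)-5-[(S)-7-(2-bromo-3,5-dimethoxyphenyl)-7-hydroxyheptyl]dihydrofuran-2(3H)-one | COc1cc(OC)c(Br)c(c1)[C@@H](O)CCCCCC[C@H]1CCC(=O)O1 | intermediate
8 | (S)-butane-1,3-diol | C[C@H](O)CCO | starting material
9 | (S)-4-bromobutan-2-ol | C[C@H](O)CCBr | intermediate
10 | (R)-1-bromo-3-chlorobutane | C[C@@H](Cl)CCBr | intermediate
11 | [(R)-3-chlorobutyl]magnesium bromide | C[C@@H](Cl)CC[Mg]Br | intermediate
12 | bromomagnesium (5S)-2-[(R)-3-chlorobutyl]-5-[(S)-7-(2-bromo-3,5-dimethoxyphenyl)-7-(chloromagnesiooxy)heptyl]tetrahydrofuran-2-olate, both epimers at the hemiketal carbon | C[C@@H](Cl)CCC1(O[Mg]Br)CC[C@H](CCCCCC[C@H](O[Mg]Cl)c2cc(OC)cc(OC)c2Br)O1 | intermediate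
13 | (S)-1-(2-bromo-3,5-dimethoxyphenyl)-7-[(2S,5S,7S)-7-methyl-1,6-dioxaspiro[4.4]nonan-2-yl]heptan-1-ol | COc1cc(OC)c(Br)c(c1)[C@@H](O)CCCCCC[C@H]1CC[C@]2(CC[C@H](C)O2)O1 | intermediate
14 | (S)-5,7-dimethoxy-3-{6-[(2S,5S,7S)-7-methyl-1,6-dioxaspiro[4.4]nonan-2-yl]hexyl}isobenzofuran-1(3H)-one | COc1cc(OC)c2c(c1)[C@H](CCCCCC[C@H]1CC[C@]3(CC[C@H](C)O3)O1)OC2=O | target

**Total step count:** 6.
**Longest linear sequence:** 4 steps (1 → 3 → 7 → 13 → 14; the branch 8 → 9 → 10 → 13 → 14 is equally long).

**Steps most likely to fail**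

Step 5. The displacement of a secondary chloride by a hindered hemiketal alkoxide may be too slow. The ketone enolate of the ring-opened form may close a cyclopropane instead, a second equivalent of 11 may add on warming, and the closure may be unselective at the spiro carbon. The fallback closes the spiroketal the classical way, with O1 brought in on C2, and uses known chemistry only. It sets out from 9 and 7 and comes back at 13. Compound 9 is silylated (TBSCl, imidazole, DMF) to (S)-(4-bromobutan-2-yloxy)(tert-butyl)dimethylsilane F1. Its Grignard reagent [(S)-3-(tert-butyldimethylsilyloxy)butyl]magnesium bromide F2 (Mg, THF) is added at −78 °C to the lactone of 7, whose hydroxyl is first masked with i-PrMgCl. This should give the hydroxy ketone (1S,8S,14S)-1-(2-bromo-3,5-dimethoxyphenyl)-14-(tert-butyldimethylsilyloxy)-1,8-dihydroxypentadecan-11-one F3. Camphorsulfonic acid in MeOH then removes the silyl group and closes both rings to 13 with retention at the methyl carbon; the spiro epimers are separated as before.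

Step 2. Boron–zinc exchange may be incomplete, an uncatalysed background addition may erode facial selectivity at the carbinol, and only one alkyl group per zinc is transferred. The fallback sets out from 4 and 1 and comes back at 7. Brown allylation of 4 with (−)-B-allyldiisopinocampheylborane (Et2O, −78 °C; NaOH, H2O2) should give (S)-1-(2-bromo-3,5-dimethoxyphenyl)but-3-en-1-ol F4. Compound 1 and the cuprate from but-3-enylmagnesium bromide and CuI give (S)-5-(pent-4-en-1-yl)dihydrofuran-2(3H)-one F5. Cross-metathesis of F4 with excess F5 (second-generation Grubbs catalyst, CH2Cl2, 40 °C) gives (S)-5-[(S,E)-7-(2-bromo-3,5-dimethoxyphenyl)-7-hydroxyhept-4-en-1-yl]dihydrofuran-2(3H)-one F6. Diimide reduction (2-nitrobenzenesulfonyl hydrazide, Et3N, CH2Cl2) then saturates the alkene without cleaving the aryl bromide and gives 7.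

Step 6. Oxidative addition into the electron-rich, doubly ortho-substituted C–Br bond may stall, and β-hydride elimination from a palladium alkoxide may oxidise the carbinol with loss of bromine. The fallback sets out from 13 and comes back at 14. n-BuLi (2.2 equiv, THF, −78 °C) deprotonates the hydroxyl and exchanges bromine for lithium. CO2 then gives 2-{(S)-1-hydroxy-7-[(2S,5S,7S)-7-methyl-1,6-dioxaspiro[4.4]nonan-2-yl]heptyl}-4,6-dimethoxybenzoic acid F7, which should lactonise to 14 on work-up at pH 4–5 or with EDC and DMAP. Acid strong enough to epimerise the spiroketal is avoided.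

**Further compounds**
F1 | step 5 | (S)-(4-bromobutan-2-yloxy)(tert-butyl)dimethylsilane | C[C@H](O[Si](C)(C)C(C)(C)C)CCBr
F2 | step 5 | [(S)-3-(tert-butyldimethylsilyloxy)butyl]magnesium bromide | C[C@H](O[Si](C)(C)C(C)(C)C)CC[Mg]Br
F3 | step 5 | (1S,8S,14S)-1-(2-bromo-3,5-dimethoxyphenyl)-14-(tert-butyldimethylsilyloxy)-1,8-dihydroxypentadecan-11-one | C[C@H](O[Si](C)(C)C(C)(C)C)CCC(=O)CC[C@@H](O)CCCCCC[C@H](O)c1cc(OC)cc(OC)c1Br
F4 | step 2 | (S)-1-(2-bromo-3,5-dimethoxyphenyl)but-3-en-1-ol | COc1cc(OC)c(Br)c(c1)[C@@H](O)CC=C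
F5 | step 2 | (S)-5-(pent-4-en-1-yl)dihydrofuran-2(3H)-one | C=CCCC[C@H]1CCC(=O)O1
F6 | step 2 | (S)-5-[(S,E)-7-(2-bromo-3,5-dimethoxyphenyl)-7-hydroxyhept-4-en-1-yl]dihydrofuran-2(3H)-one | COc1cc(OC)c(Br)c(c1)[C@@H](O)C/C=C/CCC[C@H]1CCC(=O)O1
F7 | step 6 | 2-{(S)-1-hydroxy-7-[(2S,5S,7S)-7-methyl-1,6-dioxaspiro[4.4]nonan-2-yl]heptyl}-4,6-dimethoxybenzoic acid | COc1cc(OC)c(C(=O)O)c(c1)[C@@H](O)CCCCCC[C@H]1CC[C@]2(CC[C@H](C)O2)O1
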